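The numbers of this flask are those of an exercise, and the outcome is calculated.

Time in contact with free catalyst is what these set-ups hand out differently, so you count that, and you work with the fraction left, not the fraction made.

the same everywhere: catalyst 2.4 mol%; added ligand 18 mM
- west: substrate 0.50 M; time 30 min; everything together in a closed stirred flask, run for 30 min
- north: substrate 0.50 M (fed, over 15.0 min); time 30 min; all but substrate at the start; substrate goes in evenly over 15.0 min, the run ends at 30 min
- south-west: substrate 0.50 M; a single well-mixed tank run continuously and read at steady state, 30 min in it on average

    substrate ⇌ other conformer (K1 = 0.0205, k1 = 0.0279 s⁻¹)
    substrate + catalyst → catalyst + target (k2 = 0.0896 M⁻¹ s⁻¹)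
    catalyst + other conformer → catalyst + isomer of the product (k3 = 0.105 M⁻¹ s⁻¹)
    catalyst + added ligand ⇌ idle complex, settled at all times (K4 = 51 M⁻¹)

- the stated concentrations are those of everything mixed, before any reaction; amounts are the same in each set-up
- the feed brings no volume worth counting
- run time (west): 30 min

- the set-up with the highest amount of target at the outlet or at the end, in percent of the substrate put in ("none" if the first two lie within 2 percentage points) (west / north / south-west / none)
- amount of target at the outlet or at the end, in percent of the substrate put in, west
- amount of target at the outlet or at the end, in percent of the substrate put in, north
- amount of target at the outlet or at the end, in percent of the substrate put in, south-west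

**Free catalyst.** You charge 12.0 mM of catalyst. With the added ligand held at its full charge, free catalyst is 6.26 mM, a floor. Binding takes up no more ligand than the 12.0 mM of catalyst charged, so at least 6.00 mM of ligand stays free, and the ceiling is 9.19 mM.

**One pool.** The other conformer returns to substrate at 1.36 s⁻¹, while free catalyst drains it at no more than 9.65 × 10⁻⁴ s⁻¹, far slower. So you treat both conformers as one pool, which decays pseudo-first-order, its rate constant being free catalyst times a weighted constant of 0.0899 M⁻¹ s⁻¹. Target takes 97.7% of what reacts.

**The bracket.** For west, floor and ceiling give target at 62.2% to 75.6% of the substrate put in. Solving the binding balance tightens this: free catalyst is 7.18 mM, and the idle complex holds the other 4.82 mM. The pool then decays at 0.0387 min⁻¹, and over 30 min that gives 1.16; this product is the contact number.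

**Fraction left.** In west, exp(−contact number) leaves 31.3%, so I expect 67.1% of target. The north feed, spread over 15.0 min, leaves 42.4%, which gives 56.2%. The south-west tank, with 1/(1+contact number), leaves 46.3%, which gives 52.5%. West stands highest.

**The forecast.** It names west, with 67.1% for west, which stands inside the bracket for west, 56.2% for north and 52.5% for south-west, on the ground that “only first-order conversion separates the set-ups”.

**The outcome.** West gives 67.1%, north 56.2%, and south-west 52.5%, so west leads. At steady state the outlet of the south-west tank carries 45.3% of the substrate charged as substrate and 0.928% as other conformer. Give that tank ten times the residence time and the contact number becomes 11.6, which leaves 7.93% and reckons to 90.0% of target; the tank there gives 89.9%.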